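## Structural features

The target is a 2,6-disubstituted hydroquinone (ring A, methyl on C6, side chain on C2) joined through the benzylic methylene C1' to a twelve-carbon chain, whose last carbon C12' is bonded to C2 (C13') of a 4-methylfuran (ring B). The chain holds three trisubstituted E alkenes (C2'=C3', C6'=C7', C10'=C11', each with its methyl on the carbon remote from ring A) and a single stereocentre, the (R)-carbinol C5'. No other stereocentre stands next to C5', so its configuration must be set in the absolute sense. C5' is allylic to C6'=C7' and homoallylic to C2'=C3', and C1' is both benzylic and allylic. The fragile groups are the hydroquinone (air oxidation to the quinone, fastest as the phenoxide), the electron-rich 2,4-dialkylfuran (acid, oxidants, electrophiles), the secondary allylic alcohol (ionisation and allylic transposition under acid) and the 1,4- and 1,5-diene arrays (alkene migration). The real difficulties are placing the isolated C5' centre between two stereodefined trisubstituted alkenes, securing the 2,4- and not the 2,3-pattern on ring B, and unmasking hydroquinone and carbinol at the end without acid or oxidant. The key step uses the array O–C5'–C4'H2–C3'(CH3)=C2'H: with C6' at the acid level this is an α-oxygenated γ,δ-unsaturated acid, the product of an ester enolate [3,3] shift of the glycolate of a C2' allylic alcohol. That shift forms C4'–C5', the E C2'=C3' alkene and the C5' configuration in one event.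

## Logic of the disconnections

**35 from 34.** Two aryl O–Si bonds and the O–Si bond of a silylated formaldehyde acetal on O5' are restored. Hydroquinone and allylic carbinol are the groups most easily damaged, so they stay masked to the end, and all three masks fall to fluoride at room temperature in one operation. An alkoxymethyl ether is needed on O5' for chelation in step 10. A 2-(trimethylsilyl)ethoxymethyl ether would chelate equally, but on a secondary allylic alcohol it yields to fluoride only on prolonged heating, which ring A and ring B would not tolerate; the (triisopropylsilyloxy)methyl acetal keeps the chelating oxygen and is fluoride-labile. The demand is oxygen-free, buffered fluoride.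

**34 from 33.** A phenylsulfonyl group is put back on C9' (one C–S bond). It makes C9' a carbanion site for the next cut. The forward reduction must deliver hydrogen to C9' and leave C10'=C11' in place and E.

**33 from 22 and 31.** The C8'–C9' bond is cut, midway between two allyl units. Each half carries its alkenes already fixed: 22 holds ring A, C5' and two alkenes, 31 holds ring B and the third alkene, so the route becomes convergent. The anion must react at the carbon α to sulfur and displace bromide at C8' without allylic transposition.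

**31 from 29, and 29 from 26 and 28.** Ring B is taken back to a butenolide and the C12'–C13' bond is cut. A preformed β-methylfuran has two free α positions that metalation does not distinguish reliably; the butenolide has a single nucleophilic carbon, remote from the methyl group, so the 2,4-pattern follows from the construction. The alkylation must go through C5 of 28 and at the CH2Br terminus of 26.

**26 from 25, 24 and 23; 28 from 27.** These are functional group changes on C5 units (C–Br, C–O, C–S and O–Si bonds). The allylic oxidation must select the methyl group trans to the chain.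

**22 from 21 and 20; 20 from 18 and 19.** The C6'=C7' alkene is cut. A stabilised α-branched ylide gives the E enoate reliably and adds C7', its methyl and C8'. The α-alkoxy aldehyde 18 must not epimerise.

**18 from 17 and 16.** Only the oxidation level of C6' changes. The partial reduction must stop at the aldehyde.

**16 from 12 (key step).** C4'–C5' is cut, the alkene moved from C2'=C3' to C3'=C4', and C2'–O reconnected. One stereocentre and one alkene geometry are traded for a carbinol centre at C2' that is easy to resolve. A chair model was checked: (R)-C2', a Z ketene acetal and an equatorial arylmethyl group give (R)-C5' and E C2'=C3'. The descriptor stays R through 16–35 because the ranking O > C6' > C4' never changes. The demand is a single ketene acetal geometry and a chair transition state.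

**12 from 8 and 11; 11 from 10 and 9.** The ester C–O bond is cut, then the acetal and ester bonds of the glycolate unit. The esterification must retain C2'.

**8 from 7; 7 from 6.** The C2'–C3' bond is cut (isopropenyl nucleophile plus aldehyde); the absolute configuration comes from a kinetic resolution. The addition must outrun enolisation of the arylacetaldehyde.

**6 from 4, 3, 2 and 1.** The allyl C=C bond is the latent aldehyde; the two oxygen functions of ring A come from para-oxidation of the phenol. The substitution pattern of ring A is bought ready-made in 1.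

## Other disconnections considered

**Alternative 1:** The cut is three bonds of ring A, C2–C3, C1–C6 and C5–C6 (ring numbered from the chain-bearing C1; C3 and C6 carry oxygen, C5 the methyl). Forward, the chromium carbene complex A2 (zerovalent chromium) and the terminal alkyne A3, which already holds the whole side chain, combine with one carbonyl ligand in a Dötz benzannulation to give the 4-methoxyphenol A1.
- In favour: the ring is assembled with all four substituents placed by the mechanism, and the air-sensitive hydroquinone level appears only at the end.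
- Against: A3 is a 1,4-enyne whose C1' methylene isomerises easily towards allene or conjugated isomers. Its C2'=C3' alkene sits where it can intercept the vinylcarbene or ketene intermediates. Chromium is used stoichiometrically. The C3 methyl ether must then be removed, in practice by oxidative demethylation to the quinone and reduction, in the presence of ring B and three alkenes. The step does nothing for C5', which A3 must already contain.
- Comparison: on structure it is the equal or the better of the chosen plan in convergence and in postponing ring A. The chosen plan, however, buys the ring A pattern in 1, so ring construction solves a problem that is not there. On mechanism, a multi-stage organometallic cascade with several branch points stands against one concerted rearrangement. On step economy, the synthesis of A3 is essentially the whole chain plus an alkyne, followed by demethylation and desilylation, so it should be longer.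

**Alternative 2:** The cut is C12'–C13'. Forward, the silyloxyfuran 28 is alkylated at C5, with silver promotion, by the C12' allylic bromide A5 of the complete chain, giving butenolide A4 as both C13' epimers; reduction to the lactol and dehydration would then form ring B.
- In favour: the ring B pattern is fixed by construction, which is the same principle as in the chosen plan and its equal. The acid-sensitive furan is absent during every C–C bond formation, which is better than the chosen plan, where ring B must survive a sulfonyl carbanion and a palladium step.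
- Against: the least predictable C–C bond formation would be run on the most valuable intermediate. A5 is a geranyl-type bromide whose cation can be captured at C10' or by the C6'=C7' alkene. The lactone reduction and acid-induced aromatisation would take place next to the C5' allylic silyl ether. C5' still needs its own asymmetric step.
- Comparison: on structure the idea is shared, but the chosen plan applies it to a C5 sulfone where failure is cheap. On mechanism the two are equal. On step economy the counts should be similar, and alternative 2 is the more linear.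

**Alternative 3:** The cut is the C5'–H bond. Forward, a nicotinamide-cofactor-dependent ketoreductase with enzymatic cofactor recycling reduces the dienone A7 to the (R)-carbinol A6.
- In favour: the centre is set last and by the catalyst alone. No material is lost to a resolution and O5' needs no protecting group, both better than the chosen plan. The neutral aqueous medium suits ring B.
- Against: A7 is a ketone with two large flanks of similar size and is very lipophilic, so activity and selectivity depend on enzyme screening and cosolvent tolerance and cannot be argued from a model. The β,γ-alkene C2'=C3' can move into conjugation with the C5' carbonyl during the assembly of A7 or in buffer. The assembly of A7 itself needs an acylation at C5' that avoids this.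
- Comparison: on structure it separates skeleton from stereochemistry and is the equal or the better in flexibility. On mechanism the chosen plan is the more predictable, its outcome following from a chair transition state. On step economy alternative 3 should be shorter if a suitable enzyme exists, and about equal if a chemical oxazaborolidine reduction had to replace it.

Key step: step 10

Remarks on the chemistry (assumptions): the tartrate-mediated resolution of 7 is taken to follow the usual sense for secondary allylic alcohols, with the isopropenyl group as the alkene arm. C9' of 33 and C13' of 29 and 30 are formed without control and written without descriptors, since both centres are removed later.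

Abbreviations in the step lines: Ar = 2,5-bis(tert-butyldimethylsilyloxy)-3-methylphenyl; OTOM = [(triisopropylsilyl)oxy]methoxy. Full names stand in the compound list.

## Steps

Step 1
Reactants: 1 2-allyl-6-methylphenol
Product: 2 2-allyl-6-methyl-1,4-benzoquinone
Conditions: Co(salen) [Co(C16H14N2O2), divalent cobalt] (5 mol %), O2 (1 atm), DMF, rt
Reagents that add atoms: dioxygen, O=O
Why: Cobalt–salen-catalysed aerobic oxidation of a 2,6-disubstituted phenol; the phenoxyl radical is trapped by O2 at the only free activated position (para) and the peroxide collapses to the para-quinone.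

Step 2
Reactants: 2 2-allyl-6-methyl-1,4-benzoquinone
Product: 3 2-allyl-6-methylbenzene-1,4-diol
Conditions: Na2S2O4, EtOAc/H2O, rt, under N2
Reagents that add atoms: none
Why: Dithionite reduction of a quinone to the hydroquinone (two electrons, two protons); the isolated allyl alkene is inert.

Step 3
Reactants: 3 2-allyl-6-methylbenzene-1,4-diol
Product: 4 2-allyl-1,4-bis(tert-butyldimethylsilyloxy)-6-methylbenzene
Conditions: t-BuMe2SiCl (2.6 equiv), imidazole (5 equiv), DMF, rt → 40 °C
Reagents that add atoms: tert-butyldimethylsilyl chloride, CC(C)(C)[Si](C)(C)Cl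
Why: Imidazole-promoted O-silylation; the flanked C1 hydroxyl reacts more slowly but 2,6-dialkylphenols are silylated under these conditions, and the bis-silyl ether removes both the acidity and the oxidisability of ring A.

Step 4
Reactants: 4 2-allyl-1,4-bis(tert-butyldimethylsilyloxy)-6-methylbenzene
Product: 6 2-Ar-acetaldehyde, via vicinal diol 5 (not isolated)
Conditions: OsO4 (2 mol %), NaIO4 (4 equiv), 2,6-lutidine (2 equiv), dioxane/H2O 3:1, rt
Reagents that add atoms: osmium tetroxide, O=[Os](=O)(=O)=O (catalytic oxygen carrier); sodium periodate, [Na+].[O-]I(=O)(=O)=O (terminal oxidant)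
Why: Lemieux–Johnson cleavage: dihydroxylation of the terminal alkene and periodate scission of diol 5 give the arylacetaldehyde; this avoids ozone, which would also attack the electron-rich ring, and lutidine keeps the medium from turning acidic.

Step 5
Reactants: 6 2-Ar-acetaldehyde
Product: 7 rac-1-Ar-3-methylbut-3-en-2-ol
Conditions: CH2=C(CH3)MgBr (1.5 equiv), CeCl3 (1.5 equiv, anhydrous), THF, −78 °C; aq. NH4Cl
Reagents that add atoms: isopropenylmagnesium bromide, CC(=C)[Mg]Br
Why: 1,2-Addition of an alkenyl Grignard reagent forms C2'–C3'; CeCl3 lowers the basicity of the nucleophile so that enolisation of the arylacetaldehyde does not compete. The carbinol is formed racemic.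

Step 6
Reactants: 7 rac-1-Ar-3-methylbut-3-en-2-ol
Product: 8 (2R)-1-Ar-3-methylbut-3-en-2-ol
Conditions: Ti(OiPr)4 (0.2 equiv), L-(+)-diisopropyl tartrate (0.24 equiv), t-BuOOH (0.6 equiv), 4 Å molecular sieves, CH2Cl2, −20 °C
Reagents that add atoms: none
Why: Sharpless kinetic resolution of a secondary allylic alcohol: with the L-(+)-tartrate the (S)-carbinol should be epoxidised much faster, so the (R)-carbinol 8 is recovered once slightly more than half of 7 is consumed, and the epoxy alcohol is removed by chromatography. The C2' configuration, the source of all later chirality, is fixed here.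

Step 7
Reactants: 9 methyl glycolate
Product: 10 methyl 2-OTOM-acetate
Conditions: i-Pr3SiOCH2Cl (1.2 equiv), i-Pr2NEt (1.5 equiv), CH2Cl2, 0 °C → rt
Reagents that add atoms: (triisopropylsiloxy)methyl chloride, CC(C)[Si](OCCl)(C(C)C)C(C)C
Why: O-Alkylation of the primary alcohol by an α-chloro ether, as with methoxymethyl chloride, gives the mixed formaldehyde acetal.

Step 8
Reactants: 10 methyl 2-OTOM-acetate
Product: 11 2-OTOM-acetic acid
Conditions: LiOH·H2O (1.5 equiv), THF/H2O 3:1, 0 °C; cold 1 M HCl to pH 4, extraction
Reagents that add atoms: lithium hydroxide, [Li+].[OH-]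
Why: Saponification of an unhindered methyl ester; the silylated acetal is stable to aqueous base and to the brief, cold, weakly acidic work-up.

Step 9
Reactants: 8 (2R)-1-Ar-3-methylbut-3-en-2-ol; 11 2-OTOM-acetic acid
Product: 12 (2R)-1-Ar-3-methylbut-3-en-2-yl 2-OTOM-acetate
Conditions: EDC·HCl (1.5 equiv), DMAP (0.2 equiv), CH2Cl2, 0 °C → rt
Reagents that add atoms: none
Why: Steglich-type carbodiimide esterification; acylation occurs on oxygen and the C2'–O bond is not touched, so the (R) configuration is retained.

Step 10
Reactants: 12 (2R)-1-Ar-3-methylbut-3-en-2-yl 2-OTOM-acetate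
Product: 16 (2R,4E)-6-Ar-4-methyl-2-OTOM-hex-4-enoic acid, via lithium enolate 13 (not isolated), via silyl ketene acetal 14 (not isolated), via trimethylsilyl ester 15 (not isolated)
Conditions: LiN(SiMe3)2 (1.5 equiv), THF, −78 °C; Me3SiCl/Et3N (1:1, 3 equiv), −78 °C → rt; then 5% aq. citric acid
Reagents that add atoms: none
Why: LiN(SiMe3)2 removes an α-hydrogen of the glycolate while lithium is held between the carbonyl oxygen and the acetal oxygen, so enolate 13 forms with these two oxygens cis, and O-silylation freezes this as the (Z)-ketene acetal 14 (13 is E by the CIP rules only because lithium ranks below carbon). On warming, 14 undergoes a concerted suprafacial [3,3]-sigmatropic shift through a chair-like six-membered transition state, breaking O–C2' and forming C4'–C5'; the closest known reaction type is the chelation-controlled Ireland–Claisen rearrangement of allylic α-alkoxyacetates. No ring is closed, the cyclic array existing only in the transition state. The arylmethyl group on C2' takes the equatorial site of the chair, which makes C2'=C3' E, and with the acetal oxygen equatorial on C5' (trans to the ring oxygen in the Z acetal) and hydrogen axial, the bond forms on the face that converts (R)-C2' into (R)-C5'. C5' is thus controlled by two elements together, the carbinol configuration set in step 6 and the ketene acetal geometry set by chelation. The selectivities needed are Z over E acetal, chair over boat and equatorial over axial arylmethyl; the five-membered lithium chelate, the acyclic substrate with an unhindered C4' methylene terminus, and the clash an axial arylmethyl group would suffer with the silyloxy-bearing carbon secure them in that order. The C3' methyl group faces only the axial hydrogen on C5', so nothing pushes the Z acetal out of the chair. Mild aqueous acid cleaves the silyl ester 15 to acid 16 without touching the aryl silyl ethers or the silylated acetal.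

Step 11
Reactants: 16 (2R,4E)-6-Ar-4-methyl-2-OTOM-hex-4-enoic acid
Product: 17 methyl (2R,4E)-6-Ar-4-methyl-2-OTOM-hex-4-enoate
Conditions: Me3SiCHN2 (2 M in hexanes, 1.3 equiv), PhMe/MeOH 4:1, 0 °C
Reagents that add atoms: trimethylsilyldiazomethane, C[Si](C)(C)C=[N+]=[N-]
Why: Methyl esterification by diazomethane released from trimethylsilyldiazomethane and methanol; the neutral conditions leave C5', the aryl silyl ethers and the acetal untouched.

Step 12
Reactants: 17 methyl (2R,4E)-6-Ar-4-methyl-2-OTOM-hex-4-enoate
Product: 18 (2R,4E)-6-Ar-4-methyl-2-OTOM-hex-4-enal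
Conditions: i-Bu2AlH (1.1 equiv), CH2Cl2, −78 °C; MeOH, then aq. KNaC4H4O6
Reagents that add atoms: none
Why: Partial reduction of an α-alkoxy ester: the aluminium hemiacetal is stabilised at −78 °C by chelation to the α-oxygen and releases the aldehyde only on work-up. Aldehyde 18 is used at once without chromatography so that the α-centre is not epimerised.

Step 13
Reactants: 18 (2R,4E)-6-Ar-4-methyl-2-OTOM-hex-4-enal; 19 ethyl 2-(triphenylphosphoranylidene)propanoate
Product: 20 ethyl (2E,4R,6E)-8-Ar-2,6-dimethyl-4-OTOM-octa-2,6-dienoate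
Conditions: CH2Cl2, rt
Reagents that add atoms: none
Why: Wittig reaction of a stabilised α-branched ylide, which gives the E trisubstituted enoate (C6'=C7'); the ylide is not basic enough to epimerise C5'.

Step 14
Reactants: 20 ethyl (2E,4R,6E)-8-Ar-2,6-dimethyl-4-OTOM-octa-2,6-dienoate
Product: 21 (2E,4R,6E)-8-Ar-2,6-dimethyl-4-OTOM-octa-2,6-dien-1-ol
Conditions: i-Bu2AlH (2.5 equiv), CH2Cl2, −78 °C → −40 °C; aq. KNaC4H4O6
Reagents that add atoms: none
Why: 1,2-Reduction of the conjugated ester to the allylic alcohol; alkene geometry and all silicon groups are retained at low temperature.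

Step 15
Reactants: 21 (2E,4R,6E)-8-Ar-2,6-dimethyl-4-OTOM-octa-2,6-dien-1-ol
Product: 22 (2E,4R,6E)-8-Ar-1-bromo-2,6-dimethyl-4-OTOM-octa-2,6-diene
Conditions: CBr4 (1.3 equiv), PPh3 (1.4 equiv), 2,6-lutidine (0.2 equiv), CH2Cl2, −20 °C → 0 °C
Reagents that add atoms: tetrabromomethane, BrC(Br)(Br)Br
Why: Appel bromination of a primary allylic alcohol, an SN2 displacement of the oxyphosphonium ion at C8' under neutral conditions; 22 is used promptly.

Step 16
Reactants: 23 1-bromo-3-methylbut-2-ene
Product: 24 [(3-methylbut-2-en-1-yl)sulfonyl]benzene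
Conditions: PhSO2Na (1.2 equiv), DMF, rt
Reagents that add atoms: sodium benzenesulfinate, [Na+].[O-]S(=O)c1ccccc1
Why: S-Alkylation of the ambident sulfinate by a primary allylic bromide gives the sulfone.

Step 17
Reactants: 24 [(3-methylbut-2-en-1-yl)sulfonyl]benzene
Product: 25 (2E)-2-methyl-4-(phenylsulfonyl)but-2-en-1-ol
Conditions: SeO2 (0.5 equiv), t-BuOOH (2.5 equiv), CH2Cl2, rt
Reagents that add atoms: selenium dioxide, O=[Se]=O (oxygen carrier); tert-butyl hydroperoxide, CC(C)(C)OO (terminal oxidant)
Why: Allylic oxidation by SeO2 (ene reaction, then [2,3]-sigmatropic shift) hydroxylates the methyl group trans to the chain of a trisubstituted alkene, so the E allylic alcohol should form; the methylene next to sulfur is deactivated. Any enal from over-oxidation is removed by chromatography.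

Step 18
Reactants: 25 (2E)-2-methyl-4-(phenylsulfonyl)but-2-en-1-ol
Product: 26 {[(2E)-4-bromo-3-methylbut-2-en-1-yl]sulfonyl}benzene
Conditions: PBr3 (0.4 equiv), Et2O, 0 °C
Reagents that add atoms: phosphorus tribromide, BrP(Br)Br
Why: The primary allylic alcohol is converted into the bromide through its phosphite ester by SN2 displacement; the E alkene is retained.

Step 19
Reactants: 27 3-methylfuran-2(5H)-one
Product: 28 trimethyl[(3-methylfuran-2-yl)oxy]silane
Conditions: Me3SiOSO2CF3 (1.1 equiv), Et3N (1.3 equiv), Et2O, 0 °C; filtration, distillation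
Reagents that add atoms: trimethylsilyl trifluoromethanesulfonate, C[Si](C)(C)OS(=O)(=O)C(F)(F)F
Why: Soft enolisation of the butenolide at its γ-carbon and O-silylation give the aromatic 2-silyloxyfuran, a dienol ether whose nucleophilic carbon is C5.

Step 20
Reactants: 26 {[(2E)-4-bromo-3-methylbut-2-en-1-yl]sulfonyl}benzene; 28 trimethyl[(3-methylfuran-2-yl)oxy]silane
Product: 29 3-methyl-5-[(2E)-2-methyl-4-(phenylsulfonyl)but-2-en-1-yl]furan-2(5H)-one
Conditions: AgOCOCF3 (1.1 equiv), CH2Cl2, −78 °C → −20 °C, dark
Reagents that add atoms: none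
Why: Silver-promoted alkylation of a 2-silyloxyfuran by an allylic bromide: silver assists departure of bromide and the dienol ether attacks through C5, the terminus not shielded by the methyl group, at the primary CH2 of the allyl unit, forming C12'–C13'. The new C13' centre is racemic and is destroyed in step 21.

Step 21
Reactants: 29 3-methyl-5-[(2E)-2-methyl-4-(phenylsulfonyl)but-2-en-1-yl]furan-2(5H)-one
Product: 31 4-methyl-2-[(2E)-2-methyl-4-(phenylsulfonyl)but-2-en-1-yl]furan, via lactol 30 (not isolated)
Conditions: i-Bu2AlH (1.2 equiv), CH2Cl2, −78 °C; then 1 M aq. HCl, 0 °C → rt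
Reagents that add atoms: none
Why: Hydride reduction of the lactone stops at lactol 30, which loses water under the acidic work-up to give the aromatic furan. Because the methyl group is α to the former carbonyl, the product is the 2-alkyl-4-methylfuran and no other isomer can form.

Step 22
Reactants: 31 4-methyl-2-[(2E)-2-methyl-4-(phenylsulfonyl)but-2-en-1-yl]furan; 22 (2E,4R,6E)-8-Ar-1-bromo-2,6-dimethyl-4-OTOM-octa-2,6-diene
Product: 33 C9'-phenylsulfonyl derivative of 34 (both C9' epimers), via lithiated sulfone 32 (not isolated)
Conditions: 31 (1.2 equiv), n-BuLi (1.15 equiv), THF, −78 °C, 30 min; then 22 (1.0 equiv), THF/DMPU, −78 °C → −40 °C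
Reagents that add atoms: none
Why: Deprotonation α to the sulfone gives the allylic sulfonyl carbanion 32, which alkylates at its α-carbon with the primary allylic bromide by SN2 and forms C8'–C9'. The C9' epimers are carried on together, the centre being removed in step 23.

Step 23
Reactants: 33 C9'-phenylsulfonyl derivative of 34
Product: 34 2-[(2E,5R,6E,10E)-3,7,11-trimethyl-12-(4-methylfuran-2-yl)-5-OTOM-dodeca-2,6,10-trien-1-yl]-1,4-bis(tert-butyldimethylsilyloxy)-6-methylbenzene
Conditions: PdCl2(dppp) (5 mol %), LiBHEt3 (2.5 equiv), THF, 0 °C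
Reagents that add atoms: none
Why: Reductive desulfonylation of an allylic sulfone: zerovalent palladium, formed in situ from the divalent precatalyst, ionises the C9'–S bond to an allylpalladium sulfinate, and hydride from LiBHEt3 is delivered to the less substituted terminus C9', so C10'=C11' should stay in place and E. The C5' acetal oxygen is too poor a leaving group to ionise.

Step 24
Reactants: 34 tris-silylated precursor
Product: 35 2-[(2E,5R,6E,10E)-5-hydroxy-3,7,11-trimethyl-12-(4-methylfuran-2-yl)dodeca-2,6,10-trien-1-yl]-6-methylbenzene-1,4-diol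
Conditions: Bu4NF (1 M in THF, 6 equiv), AcOH (3 equiv), degassed THF, 0 °C → rt, under Ar; aq. NH4Cl/Na2S2O4 work-up
Reagents that add atoms: none
Why: Fluoride cleaves the two aryl silyl ethers and the triisopropylsilyl group of the acetal, whose hemiacetal anion expels formaldehyde and frees O5'. Acetic acid buffering and exclusion of oxygen keep the hydroquinone from oxidation and the allylic alcohol and furan from acid.

## Compound list

1 | 2-methyl-6-(prop-2-en-1-yl)phenol | C=CCc1cccc(C)c1O | starting material
2 | 2-methyl-6-(prop-2-en-1-yl)cyclohexa-2,5-diene-1,4-dione | C=CCC1=CC(=O)C=C(C)C1=O | intermediate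
3 | 2-methyl-6-(prop-2-en-1-yl)benzene-1,4-diol | C=CCc1cc(O)cc(C)c1O | intermediate
4 | 1,4-bis(tert-butyldimethylsilyloxy)-2-methyl-6-(prop-2-en-1-yl)benzene | C=CCc1cc(O[Si](C)(C)C(C)(C)C)cc(C)c1O[Si](C)(C)C(C)(C)C | intermediate
5 | 3-[2,5-bis(tert-butyldimethylsilyloxy)-3-methylphenyl]propane-1,2-diol (racemic) | OCC(O)Cc1cc(O[Si](C)(C)C(C)(C)C)cc(C)c1O[Si](C)(C)C(C)(C)C | intermediate (not isolated)
6 | 2-[2,5-bis(tert-butyldimethylsilyloxy)-3-methylphenyl]acetaldehyde | O=CCc1cc(O[Si](C)(C)C(C)(C)C)cc(C)c1O[Si](C)(C)C(C)(C)C | intermediate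
7 | rac-1-[2,5-bis(tert-butyldimethylsilyloxy)-3-methylphenyl]-3-methylbut-3-en-2-ol | CC(=C)C(O)Cc1cc(O[Si](C)(C)C(C)(C)C)cc(C)c1O[Si](C)(C)C(C)(C)C | intermediate
8 | (2R)-1-[2,5-bis(tert-butyldimethylsilyloxy)-3-methylphenyl]-3-methylbut-3-en-2-ol | Cc1cc(O[Si](C)(C)C(C)(C)C)cc(C[C@@H](O)C(C)=C)c1O[Si](C)(C)C(C)(C)C | intermediate
9 | methyl 2-hydroxyacetate | COC(=O)CO | starting material
10 | methyl 2-{[(triisopropylsilyl)oxy]methoxy}acetate | COC(=O)COCO[Si](C(C)C)(C(C)C)C(C)C | intermediate
11 | 2-{[(triisopropylsilyl)oxy]methoxy}acetic acid | OC(=O)COCO[Si](C(C)C)(C(C)C)C(C)C | intermediate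
12 | (2R)-1-[2,5-bis(tert-butyldimethylsilyloxy)-3-methylphenyl]-3-methylbut-3-en-2-yl 2-{[(triisopropylsilyl)oxy]methoxy}acetate | Cc1cc(O[Si](C)(C)C(C)(C)C)cc(C[C@@H](OC(=O)COCO[Si](C(C)C)(C(C)C)C(C)C)C(C)=C)c1O[Si](C)(C)C(C)(C)C | intermediate
13 | lithium (1E)-1-{[(2R)-1-[2,5-bis(tert-butyldimethylsilyloxy)-3-methylphenyl]-3-methylbut-3-en-2-yl]oxy}-2-{[(triisopropylsilyl)oxy]methoxy}ethen-1-olate (enolate oxygen cis to the acetal oxygen) | [Li]O/C(O[C@H](Cc1cc(O[Si](C)(C)C(C)(C)C)cc(C)c1O[Si](C)(C)C(C)(C)C)C(C)=C)=C\OCO[Si](C(C)C)(C(C)C)C(C)C | intermediate (not isolated)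
14 | trimethyl{[(1Z)-1-{[(2R)-1-[2,5-bis(tert-butyldimethylsilyloxy)-3-methylphenyl]-3-methylbut-3-en-2-yl]oxy}-2-{[(triisopropylsilyl)oxy]methoxy}ethenyl]oxy}silane | C[Si](C)(C)O/C(O[C@H](Cc1cc(O[Si](C)(C)C(C)(C)C)cc(C)c1O[Si](C)(C)C(C)(C)C)C(C)=C)=C\OCO[Si](C(C)C)(C(C)C)C(C)C | intermediate (not isolated)
15 | trimethylsilyl (2R,4E)-6-[2,5-bis(tert-butyldimethylsilyloxy)-3-methylphenyl]-4-methyl-2-{[(triisopropylsilyl)oxy]methoxy}hex-4-enoate | Cc1cc(O[Si](C)(C)C(C)(C)C)cc(C/C=C(\C)C[C@@H](OCO[Si](C(C)C)(C(C)C)C(C)C)C(=O)O[Si](C)(C)C)c1O[Si](C)(C)C(C)(C)C | intermediate (not isolated)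
16 | (2R,4E)-6-[2,5-bis(tert-butyldimethylsilyloxy)-3-methylphenyl]-4-methyl-2-{[(triisopropylsilyl)oxy]methoxy}hex-4-enoic acid | Cc1cc(O[Si](C)(C)C(C)(C)C)cc(C/C=C(\C)C[C@@H](OCO[Si](C(C)C)(C(C)C)C(C)C)C(=O)O)c1O[Si](C)(C)C(C)(C)C | intermediate
17 | methyl (2R,4E)-6-[2,5-bis(tert-butyldimethylsilyloxy)-3-methylphenyl]-4-methyl-2-{[(triisopropylsilyl)oxy]methoxy}hex-4-enoate | Cc1cc(O[Si](C)(C)C(C)(C)C)cc(C/C=C(\C)C[C@@H](OCO[Si](C(C)C)(C(C)C)C(C)C)C(=O)OC)c1O[Si](C)(C)C(C)(C)C | intermediate
18 | (2R,4E)-6-[2,5-bis(tert-butyldimethylsilyloxy)-3-methylphenyl]-4-methyl-2-{[(triisopropylsilyl)oxy]methoxy}hex-4-enal | Cc1cc(O[Si](C)(C)C(C)(C)C)cc(C/C=C(\C)C[C@@H](OCO[Si](C(C)C)(C(C)C)C(C)C)C=O)c1O[Si](C)(C)C(C)(C)C | intermediate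
19 | ethyl 2-(triphenylphosphoranylidene)propanoate | CCOC(=O)C(C)=P(c1ccccc1)(c1ccccc1)c1ccccc1 | starting material
20 | ethyl (2E,4R,6E)-8-[2,5-bis(tert-butyldimethylsilyloxy)-3-methylphenyl]-2,6-dimethyl-4-{[(triisopropylsilyl)oxy]methoxy}octa-2,6-dienoate | CCOC(=O)/C(C)=C/[C@H](OCO[Si](C(C)C)(C(C)C)C(C)C)C/C(C)=C/Cc1cc(O[Si](C)(C)C(C)(C)C)cc(C)c1O[Si](C)(C)C(C)(C)C | intermediate
21 | (2E,4R,6E)-8-[2,5-bis(tert-butyldimethylsilyloxy)-3-methylphenyl]-2,6-dimethyl-4-{[(triisopropylsilyl)oxy]methoxy}octa-2,6-dien-1-ol | OC/C(C)=C/[C@H](OCO[Si](C(C)C)(C(C)C)C(C)C)C/C(C)=C/Cc1cc(O[Si](C)(C)C(C)(C)C)cc(C)c1O[Si](C)(C)C(C)(C)C | intermediate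
22 | (2E,4R,6E)-8-[2,5-bis(tert-butyldimethylsilyloxy)-3-methylphenyl]-1-bromo-2,6-dimethyl-4-{[(triisopropylsilyl)oxy]methoxy}octa-2,6-diene | BrC/C(C)=C/[C@H](OCO[Si](C(C)C)(C(C)C)C(C)C)C/C(C)=C/Cc1cc(O[Si](C)(C)C(C)(C)C)cc(C)c1O[Si](C)(C)C(C)(C)C | intermediate
23 | 1-bromo-3-methylbut-2-ene | CC(C)=CCBr | starting material
24 | [(3-methylbut-2-en-1-yl)sulfonyl]benzene | CC(C)=CCS(=O)(=O)c1ccccc1 | intermediate
25 | (2E)-2-methyl-4-(phenylsulfonyl)but-2-en-1-ol | OC/C(C)=C/CS(=O)(=O)c1ccccc1 | intermediate
26 | {[(2E)-4-bromo-3-methylbut-2-en-1-yl]sulfonyl}benzene | BrC/C(C)=C/CS(=O)(=O)c1ccccc1 | intermediate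
27 | 3-methylfuran-2(5H)-one | CC1=CCOC1=O | starting material
28 | trimethyl[(3-methylfuran-2-yl)oxy]silane | Cc1ccoc1O[Si](C)(C)C | intermediate
29 | 3-methyl-5-[(2E)-2-methyl-4-(phenylsulfonyl)but-2-en-1-yl]furan-2(5H)-one (racemic) | CC1=CC(C/C(C)=C/CS(=O)(=O)c2ccccc2)OC1=O | intermediate
30 | 3-methyl-5-[(2E)-2-methyl-4-(phenylsulfonyl)but-2-en-1-yl]-2,5-dihydrofuran-2-ol (mixture of stereoisomers) | CC1=CC(C/C(C)=C/CS(=O)(=O)c2ccccc2)OC1O | intermediate (not isolated)
31 | 4-methyl-2-[(2E)-2-methyl-4-(phenylsulfonyl)but-2-en-1-yl]furan | Cc1coc(C/C(C)=C/CS(=O)(=O)c2ccccc2)c1 | intermediate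
32 | [(2E)-3-methyl-4-(4-methylfuran-2-yl)-1-(phenylsulfonyl)but-2-en-1-yl]lithium | [Li]C(/C=C(\C)Cc1cc(C)co1)S(=O)(=O)c1ccccc1 | intermediate (not isolated)
33 | 2-[(2E,5R,6E,9RS,10E)-3,7,11-trimethyl-12-(4-methylfuran-2-yl)-9-(phenylsulfonyl)-5-{[(triisopropylsilyl)oxy]methoxy}dodeca-2,6,10-trien-1-yl]-1,4-bis(tert-butyldimethylsilyloxy)-6-methylbenzene | C/C(=C\[C@H](OCO[Si](C(C)C)(C(C)C)C(C)C)C/C(C)=C/Cc1cc(O[Si](C)(C)C(C)(C)C)cc(C)c1O[Si](C)(C)C(C)(C)C)CC(/C=C(\C)Cc1cc(C)co1)S(=O)(=O)c1ccccc1 | intermediate
34 | 2-[(2E,5R,6E,10E)-3,7,11-trimethyl-12-(4-methylfuran-2-yl)-5-{[(triisopropylsilyl)oxy]methoxy}dodeca-2,6,10-trien-1-yl]-1,4-bis(tert-butyldimethylsilyloxy)-6-methylbenzene | C/C(=C\[C@H](OCO[Si](C(C)C)(C(C)C)C(C)C)C/C(C)=C/Cc1cc(O[Si](C)(C)C(C)(C)C)cc(C)c1O[Si](C)(C)C(C)(C)C)CC/C=C(\C)Cc1cc(C)co1 | intermediate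
35 | 2-[(2E,5R,6E,10E)-5-hydroxy-3,7,11-trimethyl-12-(4-methylfuran-2-yl)dodeca-2,6,10-trien-1-yl]-6-methylbenzene-1,4-diol | C/C(=C\[C@H](O)C/C(C)=C/Cc1cc(O)cc(C)c1O)CC/C=C(\C)Cc1cc(C)co1 | target

## Step count and least certain steps

Total: 24 steps. Longest linear sequence: 16 steps (steps 1–6, 9–15 and 22–24). The side branches are steps 7–8 (acid 11) and steps 16–21 (sulfone 31).

**Step 10 (key step).** The most likely failure is incomplete chelation during enolisation, or equilibration of the enolate before it is silylated. This gives a mixture of ketene acetal geometries and, since C5' is the only stereocentre, erodes enantiomeric purity in a way that cannot be corrected by separation. Fragmentation of the enolate to a ketene and the allylic alkoxide on warming before silylation is the second risk.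
Fallback (from 6, returning at 16): the C4'–C5' bond would be made by auxiliary-controlled alkylation and not by rearrangement. Aldehyde 6 and ylide 19 would give ethyl (2E)-4-Ar-2-methylbut-2-enoate F1. Reduction with i-Bu2AlH would give (2E)-4-Ar-2-methylbut-2-en-1-ol F2, and CBr4/PPh3 would give 1-[(2E)-4-bromo-3-methylbut-2-en-1-yl]-2,5-bis(tert-butyldimethylsilyloxy)-3-methylbenzene F3. Acid 11 would be joined through its pivalic mixed anhydride to lithiated (4S)-4-benzyl-1,3-oxazolidin-2-one F4, giving (4S)-4-benzyl-3-(2-OTOM-acetyl)-1,3-oxazolidin-2-one F5. Its sodium enolate (NaN(SiMe3)2, THF, −78 °C) would be alkylated by F3 on the face away from the benzyl group (Evans alkylation) to give (4S)-4-benzyl-3-[(2R,4E)-6-Ar-4-methyl-2-OTOM-hex-4-enoyl]-1,3-oxazolidin-2-one F6. Cleavage with LiOH/H2O2 would release 16.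

**Step 20.** The bromide 26 carries an electron-withdrawing sulfonylmethyl group, so silver-assisted ionisation may be slow. The likely faults are competing attack through C3 of the silyloxyfuran or at the inner allyl terminus, and elimination towards the sulfonyl diene.
Fallback (from 28, returning at 29): the sulfone would be introduced after the C–C bond. 3-Methylbut-2-en-1-yl acetate F9 would be oxidised (SeO2, t-BuOOH) to (2E)-4-hydroxy-3-methylbut-2-en-1-yl acetate F10 and brominated (CBr4, PPh3) to (2E)-4-bromo-3-methylbut-2-en-1-yl acetate F11, an allylic partner without acidic α-sulfonyl hydrogens. Silver-promoted alkylation of 28 would give (2E)-3-methyl-4-(4-methyl-5-oxo-2,5-dihydrofuran-2-yl)but-2-en-1-yl acetate F12. A Tsuji–Trost substitution with PhSO2Na (Pd(PPh3)4, zerovalent palladium, THF/MeOH) would place sulfur on the primary terminus and give 29.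

**Step 6.** The rate difference between the enantiomers may be too small for this 1,1-disubstituted alkene next to a bulky arylmethyl group, so that high enantiomeric purity costs high conversion; at best half of the material is kept.
Fallback (from 7, returning at 8): oxidation with Dess–Martin periodinane (NaHCO3, CH2Cl2) would give 1-Ar-3-methylbut-3-en-2-one F7. Corey–Bakshi–Shibata reduction with the (S)-configured B-methyl oxazaborolidine and BH3·SMe2 at low temperature would give 8, on the premise that the isopropenyl group acts as the larger substituent.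

**Step 12.** Over-reduction to the primary alcohol and epimerisation or hydration of the α-alkoxy aldehyde during isolation are the likely faults.
Fallback (from 17, returning at 20): full reduction with LiBH4 (THF, 0 °C) would give (2R,4E)-6-Ar-4-methyl-2-OTOM-hex-4-en-1-ol F8. Oxidation with Dess–Martin periodinane (NaHCO3) in the presence of ylide 19 would then consume aldehyde 18 as it forms and give 20.

**Step 24.** The liberated hydroquinone anion may be oxidised by traces of oxygen. The formaldehyde released from the acetal may hydroxymethylate the electron-rich ring. Cleavage of the acetal silyl group may be slow under buffering.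
Fallback (from 34, returning at 35): desilylation with unbuffered Bu4NF would be followed by deliberate oxidation (Ag2O, Et2O) to 2-[(2E,5R,6E,10E)-5-hydroxy-3,7,11-trimethyl-12-(4-methylfuran-2-yl)dodeca-2,6,10-trien-1-yl]-6-methylcyclohexa-2,5-diene-1,4-dione F13. This quinone would be purified at its air-stable level and reduced with Na2S2O4 under argon as the last operation.

## Further compounds

F1 | step 10 | ethyl (2E)-4-[2,5-bis(tert-butyldimethylsilyloxy)-3-methylphenyl]-2-methylbut-2-enoate | CCOC(=O)/C(C)=C/Cc1cc(O[Si](C)(C)C(C)(C)C)cc(C)c1O[Si](C)(C)C(C)(C)C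
F2 | step 10 | (2E)-4-[2,5-bis(tert-butyldimethylsilyloxy)-3-methylphenyl]-2-methylbut-2-en-1-ol | OC/C(C)=C/Cc1cc(O[Si](C)(C)C(C)(C)C)cc(C)c1O[Si](C)(C)C(C)(C)C
F3 | step 10 | 1-[(2E)-4-bromo-3-methylbut-2-en-1-yl]-2,5-bis(tert-butyldimethylsilyloxy)-3-methylbenzene | BrC/C(C)=C/Cc1cc(O[Si](C)(C)C(C)(C)C)cc(C)c1O[Si](C)(C)C(C)(C)C
F4 | step 10 | (4S)-4-benzyl-1,3-oxazolidin-2-one | O=C1N[C@@H](Cc2ccccc2)CO1
F5 | step 10 | (4S)-4-benzyl-3-(2-{[(triisopropylsilyl)oxy]methoxy}acetyl)-1,3-oxazolidin-2-one | O=C(COCO[Si](C(C)C)(C(C)C)C(C)C)N1[C@@H](Cc2ccccc2)COC1=O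
F6 | step 10 | (4S)-4-benzyl-3-[(2R,4E)-6-[2,5-bis(tert-butyldimethylsilyloxy)-3-methylphenyl]-4-methyl-2-{[(triisopropylsilyl)oxy]methoxy}hex-4-enoyl]-1,3-oxazolidin-2-one | Cc1cc(O[Si](C)(C)C(C)(C)C)cc(C/C=C(\C)C[C@@H](OCO[Si](C(C)C)(C(C)C)C(C)C)C(=O)N2[C@@H](Cc3ccccc3)COC2=O)c1O[Si](C)(C)C(C)(C)C
F7 | step 6 | 1-[2,5-bis(tert-butyldimethylsilyloxy)-3-methylphenyl]-3-methylbut-3-en-2-one | CC(=C)C(=O)Cc1cc(O[Si](C)(C)C(C)(C)C)cc(C)c1O[Si](C)(C)C(C)(C)C
F8 | step 12 | (2R,4E)-6-[2,5-bis(tert-butyldimethylsilyloxy)-3-methylphenyl]-4-methyl-2-{[(triisopropylsilyl)oxy]methoxy}hex-4-en-1-ol | Cc1cc(O[Si](C)(C)C(C)(C)C)cc(C/C=C(\C)C[C@@H](OCO[Si](C(C)C)(C(C)C)C(C)C)CO)c1O[Si](C)(C)C(C)(C)C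
F9 | step 20 | 3-methylbut-2-en-1-yl acetate | CC(C)=CCOC(C)=O
F10 | step 20 | (2E)-4-hydroxy-3-methylbut-2-en-1-yl acetate | CC(=O)OC/C=C(\C)CO
F11 | step 20 | (2E)-4-bromo-3-methylbut-2-en-1-yl acetate | CC(=O)OC/C=C(\C)CBr
F12 | step 20 | (2E)-3-methyl-4-(4-methyl-5-oxo-2,5-dihydrofuran-2-yl)but-2-en-1-yl acetate (racemic) | CC(=O)OC/C=C(\C)CC1C=C(C)C(=O)O1
F13 | step 24 | 2-[(2E,5R,6E,10E)-5-hydroxy-3,7,11-trimethyl-12-(4-methylfuran-2-yl)dodeca-2,6,10-trien-1-yl]-6-methylcyclohexa-2,5-diene-1,4-dione | C/C(=C\[C@H](O)C/C(C)=C/CC1=CC(=O)C=C(C)C1=O)CC/C=C(\C)Cc1cc(C)co1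
A1 | alternative 1 | 4-methoxy-2-methyl-6-[(2E,5R,6E,10E)-5-(tert-butyldimethylsilyloxy)-3,7,11-trimethyl-12-(4-methylfuran-2-yl)dodeca-2,6,10-trien-1-yl]phenol | COc1cc(C)c(O)c(C/C=C(\C)C[C@@H](O[Si](C)(C)C(C)(C)C)/C=C(\C)CC/C=C(\C)Cc2cc(C)co2)c1
A2 | alternative 1 | pentacarbonyl[(2E)-1-methoxybut-2-en-1-ylidene]chromium | COC(/C=C/C)=[Cr].[C-]#[O+].[C-]#[O+].[C-]#[O+].[C-]#[O+].[C-]#[O+]
A3 | alternative 1 | tert-butyl(dimethyl){[(4E,7R,8E,12E)-5,9,13-trimethyl-14-(4-methylfuran-2-yl)tetradeca-4,8,12-trien-1-yn-7-yl]oxy}silane | C#CC/C=C(\C)C[C@@H](O[Si](C)(C)C(C)(C)C)/C=C(\C)CC/C=C(\C)Cc1cc(C)co1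
A4 | alternative 2 | 5-[(2E,6E,8R,10E)-12-[2,5-bis(tert-butyldimethylsilyloxy)-3-methylphenyl]-8-(tert-butyldimethylsilyloxy)-2,6,10-trimethyldodeca-2,6,10-trien-1-yl]-3-methylfuran-2(5H)-one (both C5 epimers) | Cc1cc(O[Si](C)(C)C(C)(C)C)cc(C/C=C(\C)C[C@@H](O[Si](C)(C)C(C)(C)C)/C=C(\C)CC/C=C(\C)CC2C=C(C)C(=O)O2)c1O[Si](C)(C)C(C)(C)C
A5 | alternative 2 | 1-[(2E,5R,6E,10E)-12-bromo-5-(tert-butyldimethylsilyloxy)-3,7,11-trimethyldodeca-2,6,10-trien-1-yl]-2,5-bis(tert-butyldimethylsilyloxy)-3-methylbenzene | Cc1cc(O[Si](C)(C)C(C)(C)C)cc(C/C=C(\C)C[C@@H](O[Si](C)(C)C(C)(C)C)/C=C(\C)CC/C=C(\C)CBr)c1O[Si](C)(C)C(C)(C)C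
A6 | alternative 3 | (2E,5R,6E,10E)-1-[2,5-bis(tert-butyldimethylsilyloxy)-3-methylphenyl]-3,7,11-trimethyl-12-(4-methylfuran-2-yl)dodeca-2,6,10-trien-5-ol | Cc1cc(O[Si](C)(C)C(C)(C)C)cc(C/C=C(\C)C[C@@H](O)/C=C(\C)CC/C=C(\C)Cc2cc(C)co2)c1O[Si](C)(C)C(C)(C)C
A7 | alternative 3 | (2E,6E,10E)-1-[2,5-bis(tert-butyldimethylsilyloxy)-3-methylphenyl]-3,7,11-trimethyl-12-(4-methylfuran-2-yl)dodeca-2,6,10-trien-5-one | Cc1cc(O[Si](C)(C)C(C)(C)C)cc(C/C=C(\C)CC(=O)/C=C(\C)CC/C=C(\C)Cc2cc(C)co2)c1O[Si](C)(C)C(C)(C)C
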